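**Target:** CNP0124069.2, (1S,3R,4R,7S,12S,13R,14R)-3,4-epoxy-7,13-dihydroxycembra-8(19),15(17)-dien-16,14-olide.

## Retrosynthetic overview

1. Last ring: the 14-membered carbocycle is closed at C7–C8 by a nickel-catalysed reductive coupling of a C7 aldehyde with a terminal C8≡C19 alkyne. This one step gives the ring, the exocyclic methylene and the C7 carbinol; only desilylation follows. (The usual choice would be a Nozaki–Hiyama–Kishi or metathesis closure.)
2. Before that, a reagent-controlled Shi epoxidation installs the C3–C4 oxirane on the acyclic lactone.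
3. First ring: the cis α-methylene-γ-butyrolactone comes from a chelation-controlled indium Barbier union (C1–C14) of an α-hydroxy aldehyde (fragment E, C8–C14) with a (Z)-2-(bromomethyl)enoate (fragment W, C1–C7 and C15–C17).
4. Fragment E: Sharpless epoxidation of crotyl alcohol, then cuprate opening (C12, C13). Fragment W: Negishi carboalumination/oxirane, vinylalumination, SN2' bromination.
5. Ring order: lactone, then oxirane, then carbocycle.

Assumption: positions are cited in cembrane numbering (C1 lactone CH, C3/C4 oxirane, C7 allylic carbinol, C8=C19 methylene, C12 CHMe, C13 carbinol, C14 lactone CH–O, C15=C17 methylene, C16 lactone C=O); crude aldehydes used directly count as isolated.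

## Route

Step 1
Reactants: 1 (E)-but-2-en-1-ol
Product: 3 tert-butyl{[(2S,3S)-3-methyloxiran-2-yl]methoxy}diphenylsilane, via epoxy alcohol 2 (not isolated)
Conditions: Ti(OiPr)4 (0.1 equiv), L-(+)-diisopropyl tartrate (0.12 equiv), t-BuOOH (1.5 equiv), 4 Å MS, CH2Cl2, −20 °C; then TBDPSCl, Et3N, DMAP (cat.), −20 → 0 °C
Reagents that add atoms: tert-butyl hydroperoxide CC(C)(C)OO; tert-butyl(chloro)diphenylsilane CC(C)(C)[Si](Cl)(c1ccccc1)c1ccccc1
Why: Sharpless asymmetric epoxidation, in which the L-(+)-tartrate catalyst delivers oxygen to the face that gives the (2S,3S)-epoxide (future C13 and the carbon that becomes C12), and in situ silylation makes the volatile epoxy alcohol isolable and places a bulky group next to C2.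

Step 2
Reactants: 3 tert-butyl{[(2S,3S)-3-methyloxiran-2-yl]methoxy}diphenylsilane; 4 (5-chloropent-1-yn-1-yl)trimethylsilane
Product: 6 (2R,3S)-1-{[tert-butyl(diphenyl)silyl]oxy}-3-methyl-8-(trimethylsilyl)oct-7-yn-2-ol, via Grignard reagent 5 (not isolated)
Conditions: 4, Mg, THF, 60 °C; then CuI (0.1 equiv), 3, THF, −30 → 0 °C
Reagents that add atoms: none
Why: Copper-catalysed Grignard opening of the epoxide (SN2) at the methyl-bearing carbon, remote from the bulky silyloxymethyl group, with inversion, which converts the trans-epoxide into the syn 2-hydroxy-3-methyl array (C12 S, C13 R).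

Step 3
Reactants: 6 (2R,3S)-1-{[tert-butyl(diphenyl)silyl]oxy}-3-methyl-8-(trimethylsilyl)oct-7-yn-2-ol
Product: 7 (2R,3S)-3-methyloct-7-yne-1,2-diol
Conditions: TBAF (2.5 equiv), THF, 0 → 23 °C
Reagents that add atoms: none
Why: Fluoride cleaves the O–Si and the C(sp)–Si bond in one operation without touching either stereocentre.

Step 4
Reactants: 7 (2R,3S)-3-methyloct-7-yne-1,2-diol
Product: 8 (2R,3S)-2-hydroxy-3-methyloct-7-ynal
Conditions: TEMPO (0.1 equiv), PhI(OAc)2 (1.1 equiv), CH2Cl2, 23 °C; used crude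
Reagents that add atoms: none
Why: TEMPO/PhI(OAc)2 oxidation (Piancatelli–Margarita), in which the oxoammonium ion oxidises the primary carbinol much faster than the secondary one, under neutral conditions that do not epimerise C13.

Step 5
Reactants: 9 tert-butyl(dimethyl)(pent-4-yn-1-yloxy)silane; 10 oxirane
Product: 13 (3E)-7-{[tert-butyl(dimethyl)silyl]oxy}-4-methylhept-3-en-1-ol, via alkenyldimethylalane 11 (not isolated), via lithium alkenylalanate 12 (not isolated)
Conditions: Me3Al (2 equiv), Cp2ZrCl2 (0.25 equiv), CH2Cl2, 0 → 23 °C; n-BuLi, THF–hexane, −78 °C; oxirane, −78 → 0 °C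
Reagents that add atoms: trimethylaluminium C[Al](C)C
Why: Negishi zirconium-catalysed carboalumination adds Me–Al syn across the alkyne (E-trisubstituted alkene, C4 methyl), and the derived alanate opens oxirane with retention of alkene geometry to add C1 and C2.

Step 6
Reactants: 13 (3E)-7-{[tert-butyl(dimethyl)silyl]oxy}-4-methylhept-3-en-1-ol
Product: 14 (3E)-7-{[tert-butyl(dimethyl)silyl]oxy}-4-methylhept-3-enal
Conditions: Dess–Martin periodinane (1.2 equiv), CH2Cl2, 0 → 23 °C; used at once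
Reagents that add atoms: none
Why: Dess–Martin oxidation is non-basic, so the β,γ-alkene does not migrate into conjugation.

Step 7
Reactants: 14 (3E)-7-{[tert-butyl(dimethyl)silyl]oxy}-4-methylhept-3-enal; 15 methyl prop-2-ynoate
Product: 17 methyl (5E)-9-{[tert-butyl(dimethyl)silyl]oxy}-3-hydroxy-6-methyl-2-methylidenenon-5-enoate, via α-alumino acrylate 16 (not isolated)
Conditions: i-Bu2AlH, N-methylmorpholine N-oxide, THF, 0 °C; 15; then 14, 0 → 23 °C
Reagents that add atoms: none
Why: Vinylalumination (an amine-free Morita–Baylis–Hillman equivalent): hydroalumination of the propiolate gives the α-alumino acrylate, which adds 1,2 to the base-sensitive aldehyde; the new carbinol centre is racemic and is erased in step 8.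

Step 8
Reactants: 17 methyl (5E)-9-{[tert-butyl(dimethyl)silyl]oxy}-3-hydroxy-6-methyl-2-methylidenenon-5-enoate
Product: 18 methyl (2Z,5E)-2-(bromomethyl)-9-{[tert-butyl(dimethyl)silyl]oxy}-6-methylnona-2,5-dienoate
Conditions: NBS (1.5 equiv), Me2S (1.8 equiv), CH2Cl2, 0 → 23 °C
Reagents that add atoms: N-bromosuccinimide O=C1CCC(=O)N1Br
Why: Corey–Kim-type bromination with allylic transposition (SN2'): bromide attacks the acrylate terminus of the alkoxysulfonium salt and gives the thermodynamically preferred (Z)-2-(bromomethyl)enoate, with the chain trans to the ester.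

Step 9
Reactants: 8 (2R,3S)-2-hydroxy-3-methyloct-7-ynal; 18 methyl (2Z,5E)-2-(bromomethyl)-9-{[tert-butyl(dimethyl)silyl]oxy}-6-methylnona-2,5-dienoate
Product: 20 (4S,5R)-4-[(2E)-6-hydroxy-3-methylhex-2-en-1-yl]-5-[(1R,2S)-1-hydroxy-2-methylhept-6-yn-1-yl]-3-methylideneoxolan-2-one, via Barbier hydroxy ester 19 (not isolated)
Conditions: In powder (1.5 equiv), THF–H2O (1:1), 23 °C; then 1 M aq. HCl, THF, 23 °C
Reagents that add atoms: none
Why: Indium Barbier allylation in water, then acid lactonisation and silyl cleavage: the (Z)-γ-substituted allylindium reacts through a chair (Zimmerman–Traxler) transition state to give the C1/C14 syn, cis-lactone relationship, and indium chelation between the aldehyde and the free α-hydroxyl (Cram chelate) gives the 13,14-syn diol, so C1 (S) and C14 (R) are set from C13.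

Step 10
Reactants: 20 (4S,5R)-4-[(2E)-6-hydroxy-3-methylhex-2-en-1-yl]-5-[(1R,2S)-1-hydroxy-2-methylhept-6-yn-1-yl]-3-methylideneoxolan-2-one
Product: 21 (4S,5R)-3-methylidene-4-{(2E)-3-methyl-6-[(triethylsilyl)oxy]hex-2-en-1-yl}-5-{(1R,2S)-2-methyl-1-[(triethylsilyl)oxy]hept-6-yn-1-yl}oxolan-2-one
Conditions: Et3SiOTf (3 equiv), 2,6-lutidine (5 equiv), CH2Cl2, −78 → 0 °C
Reagents that add atoms: triethylsilyl trifluoromethanesulfonate CC[Si](CC)(CC)OS(=O)(=O)C(F)(F)F
Why: Silylation with a silyl triflate protects the hindered C13 carbinol (locking the γ-lactone) and turns the C7 hydroxyl into a primary triethylsilyl ether that can later be oxidised directly.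

Step 11
Reactants: 21 (4S,5R)-3-methylidene-4-{(2E)-3-methyl-6-[(triethylsilyl)oxy]hex-2-en-1-yl}-5-{(1R,2S)-2-methyl-1-[(triethylsilyl)oxy]hept-6-yn-1-yl}oxolan-2-one
Product: 22 (4S,5R)-3-methylidene-4-({(2R,3R)-3-methyl-3-{3-[(triethylsilyl)oxy]propyl}oxiran-2-yl}methyl)-5-{(1R,2S)-2-methyl-1-[(triethylsilyl)oxy]hept-6-yn-1-yl}oxolan-2-one
Conditions: D-fructose-derived Shi ketone (1 equiv), KHSO5 (as Oxone, 2KHSO5·KHSO4·K2SO4), NaHCO3, Bu4NHSO4 (cat.), MeCN–CH2(OMe)2–H2O, 0 °C, pH 8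
Reagents that add atoms: potassium peroxymonosulfate (KHSO5) [K+].[O-]S(=O)(=O)OO
Why: Shi asymmetric epoxidation: the chiral dioxirane attacks the only electron-rich alkene (the enoate and the alkyne are inert) through the spiro transition state that converts an E-trisubstituted alkene into the (3R,4R)-oxirane under reagent control, and the near-neutral pH spares the lactone.

Step 12
Reactants: 22 (4S,5R)-3-methylidene-4-({(2R,3R)-3-methyl-3-{3-[(triethylsilyl)oxy]propyl}oxiran-2-yl}methyl)-5-{(1R,2S)-2-methyl-1-[(triethylsilyl)oxy]hept-6-yn-1-yl}oxolan-2-one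
Product: 23 3-[(2R,3R)-2-methyl-3-({(2R,3S)-4-methylidene-2-{(1R,2S)-2-methyl-1-[(triethylsilyl)oxy]hept-6-yn-1-yl}-5-oxooxolan-3-yl}methyl)oxiran-2-yl]propanal
Conditions: (COCl)2 (4 equiv), DMSO (8 equiv), CH2Cl2, −78 → −40 °C; Et3N, −78 → 0 °C
Reagents that add atoms: none
Why: Swern oxidative desilylation: chlorodimethylsulfonium chloride attacks the unhindered primary O–SiEt3 and the resulting alkoxysulfonium salt gives the aldehyde with Et3N, while the hindered secondary silyl ether, the oxirane and the enoate are untouched, so a free C7 hydroxyl is never exposed next to the oxirane.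

Step 13
Reactants: 23 3-[(2R,3R)-2-methyl-3-({(2R,3S)-4-methylidene-2-{(1R,2S)-2-methyl-1-[(triethylsilyl)oxy]hept-6-yn-1-yl}-5-oxooxolan-3-yl}methyl)oxiran-2-yl]propanal
Product: 24 (1S,3R,4R,7S,12S,13R,14R)-3,4-epoxy-7,13-bis[(triethylsilyl)oxy]cembra-8(19),15(17)-dien-16,14-olide
Conditions: Ni(cod)2 (0.25 equiv), 1,3-bis(2,6-diisopropylphenyl)imidazolium chloride (0.25 equiv), KOt-Bu (0.25 equiv), Et3SiH (5 equiv), THF, 23 °C, syringe-pump addition of 23 to 0.005 M
Reagents that add atoms: triethylsilane CC[SiH](CC)CC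
Why: Nickel-catalysed reductive alkyne–aldehyde macrocyclisation (Montgomery type): zerovalent nickel carrying the bulky carbene couples the C7 aldehyde to the internal carbon of the terminal alkyne by oxidative cyclisation (hence the exocyclic C8=C19 methylene), Et3SiH cleaves the oxanickelacycle to the silyl ether, high dilution favours the 14-membered ring, the enoate and the trisubstituted oxirane are poorer partners than the aldehyde, and C7 is set by macrocyclic substrate control with no close precedent to predict its sense, so 7S is an assumption and the least secure point of the plan.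

Step 14
Reactants: 24 (1S,3R,4R,7S,12S,13R,14R)-3,4-epoxy-7,13-bis[(triethylsilyl)oxy]cembra-8(19),15(17)-dien-16,14-olide
Product: 25 (1S,3R,4R,7S,12S,13R,14R)-3,4-epoxy-7,13-dihydroxycembra-8(19),15(17)-dien-16,14-olide (target)
Conditions: TBAF (3 equiv), AcOH (3 equiv), THF, 0 → 23 °C
Reagents that add atoms: none
Why: Fluoride desilylation buffered with acetic acid removes both silyl ethers while the enoate and the oxirane survive and no stereocentre is touched.

## Compound list

1 | (E)-but-2-en-1-ol | C/C=C/CO | starting material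
2 | [(2S,3S)-3-methyloxiran-2-yl]methanol | C[C@@H]1O[C@H]1CO | intermediate
3 | tert-butyl{[(2S,3S)-3-methyloxiran-2-yl]methoxy}diphenylsilane | C[C@@H]1O[C@H]1CO[Si](c1ccccc1)(c1ccccc1)C(C)(C)C | intermediate
4 | (5-chloropent-1-yn-1-yl)trimethylsilane | C[Si](C)(C)C#CCCCCl | starting material
5 | [5-(trimethylsilyl)pent-4-yn-1-yl]magnesium chloride | C[Si](C)(C)C#CCCC[Mg]Cl | intermediate
6 | (2R,3S)-1-{[tert-butyl(diphenyl)silyl]oxy}-3-methyl-8-(trimethylsilyl)oct-7-yn-2-ol | C[Si](C)(C)C#CCCC[C@H](C)[C@@H](O)CO[Si](c1ccccc1)(c1ccccc1)C(C)(C)C | intermediate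
7 | (2R,3S)-3-methyloct-7-yne-1,2-diol | C#CCCC[C@H](C)[C@@H](O)CO | intermediate
8 | (2R,3S)-2-hydroxy-3-methyloct-7-ynal | C#CCCC[C@H](C)[C@@H](O)C=O | intermediate
9 | tert-butyl(dimethyl)(pent-4-yn-1-yloxy)silane | C#CCCCO[Si](C)(C)C(C)(C)C | starting material
10 | oxirane | C1CO1 | starting material
11 | {(1E)-5-{[tert-butyl(dimethyl)silyl]oxy}-2-methylpent-1-en-1-yl}dimethylalumane | C[Al](C)/C=C(\C)CCCO[Si](C)(C)C(C)(C)C | intermediate
12 | lithium butyl{(1E)-5-{[tert-butyl(dimethyl)silyl]oxy}-2-methylpent-1-en-1-yl}dimethylaluminate | [Li+].CCCC[Al-](C)(C)/C=C(\C)CCCO[Si](C)(C)C(C)(C)C | intermediate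
13 | (3E)-7-{[tert-butyl(dimethyl)silyl]oxy}-4-methylhept-3-en-1-ol | OCC/C=C(C)/CCCO[Si](C)(C)C(C)(C)C | intermediate
14 | (3E)-7-{[tert-butyl(dimethyl)silyl]oxy}-4-methylhept-3-enal | O=CC/C=C(C)/CCCO[Si](C)(C)C(C)(C)C | intermediate
15 | methyl prop-2-ynoate | C#CC(=O)OC | starting material
16 | methyl 2-[bis(2-methylpropyl)alumanyl]prop-2-enoate | C=C(C(=O)OC)[Al](CC(C)C)CC(C)C | intermediate
17 | methyl (5E)-9-{[tert-butyl(dimethyl)silyl]oxy}-3-hydroxy-6-methyl-2-methylidenenon-5-enoate (racemic at C3) | C=C(C(=O)OC)C(O)C/C=C(C)/CCCO[Si](C)(C)C(C)(C)C | intermediate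
18 | methyl (2Z,5E)-2-(bromomethyl)-9-{[tert-butyl(dimethyl)silyl]oxy}-6-methylnona-2,5-dienoate | BrC/C(C(=O)OC)=C\C/C=C(C)/CCCO[Si](C)(C)C(C)(C)C | intermediate
19 | methyl (3S,4R,5R,6S)-3-[(2E)-6-{[tert-butyl(dimethyl)silyl]oxy}-3-methylhex-2-en-1-yl]-4,5-dihydroxy-6-methyl-2-methylideneundec-10-ynoate | C#CCCC[C@H](C)[C@@H](O)[C@H](O)[C@@H](C/C=C(C)/CCCO[Si](C)(C)C(C)(C)C)C(=C)C(=O)OC | intermediate
20 | (4S,5R)-4-[(2E)-6-hydroxy-3-methylhex-2-en-1-yl]-5-[(1R,2S)-1-hydroxy-2-methylhept-6-yn-1-yl]-3-methylideneoxolan-2-one | C#CCCC[C@H](C)[C@@H](O)[C@@H]1OC(=O)C(=C)[C@@H]1C/C=C(C)/CCCO | intermediate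
21 | (4S,5R)-3-methylidene-4-{(2E)-3-methyl-6-[(triethylsilyl)oxy]hex-2-en-1-yl}-5-{(1R,2S)-2-methyl-1-[(triethylsilyl)oxy]hept-6-yn-1-yl}oxolan-2-one | C#CCCC[C@H](C)[C@@H](O[Si](CC)(CC)CC)[C@@H]1OC(=O)C(=C)[C@@H]1C/C=C(C)/CCCO[Si](CC)(CC)CC | intermediate
22 | (4S,5R)-3-methylidene-4-({(2R,3R)-3-methyl-3-{3-[(triethylsilyl)oxy]propyl}oxiran-2-yl}methyl)-5-{(1R,2S)-2-methyl-1-[(triethylsilyl)oxy]hept-6-yn-1-yl}oxolan-2-one | C#CCCC[C@H](C)[C@@H](O[Si](CC)(CC)CC)[C@@H]1OC(=O)C(=C)[C@@H]1C[C@H]1O[C@]1(C)CCCO[Si](CC)(CC)CC | intermediate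
23 | 3-[(2R,3R)-2-methyl-3-({(2R,3S)-4-methylidene-2-{(1R,2S)-2-methyl-1-[(triethylsilyl)oxy]hept-6-yn-1-yl}-5-oxooxolan-3-yl}methyl)oxiran-2-yl]propanal | C#CCCC[C@H](C)[C@@H](O[Si](CC)(CC)CC)[C@@H]1OC(=O)C(=C)[C@@H]1C[C@H]1O[C@]1(C)CCC=O | intermediate
24 | (1S,3R,4R,7S,12S,13R,14R)-3,4-epoxy-7,13-bis[(triethylsilyl)oxy]cembra-8(19),15(17)-dien-16,14-olide | C=C1CCC[C@H](C)[C@@H](O[Si](CC)(CC)CC)[C@@H]2OC(=O)C(=C)[C@@H]2C[C@H]2O[C@]2(C)CC[C@@H]1O[Si](CC)(CC)CC | intermediate
25 | (1S,3R,4R,7S,12S,13R,14R)-3,4-epoxy-7,13-dihydroxycembra-8(19),15(17)-dien-16,14-olide (CNP0124069.2) | C=C1CCC[C@H](C)[C@@H](O)[C@@H]2OC(=O)C(=C)[C@@H]2C[C@H]2O[C@]2(C)CC[C@@H]1O | target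

## Step count and risks

Total step count: 14. Longest linear sequence: 10 steps (steps 5–8, then 9–14, from 9; the branch from 1, steps 1–4 then 9–14, is equally long).

**Step 13 (nickel macrocyclisation).** The main worry is the C7 face selectivity, which rests only on the macrocycle. The fallback sets C7 by a reagent-controlled reduction instead of by the ring closure; it sets out from 24 (as obtained, mixed with its C7 epimer) and comes back at 25. The mixture is desilylated as in step 14 to give 25 together with (1S,3R,4R,7R,12S,13R,14R)-3,4-epoxy-7,13-dihydroxycembra-8(19),15(17)-dien-16,14-olide F1. MnO2 in CH2Cl2 at 23 °C oxidises only the allylic C7 carbinol of both epimers to (1S,3R,4R,12S,13R,14R)-3,4-epoxy-13-hydroxy-7-oxocembra-8(19),15(17)-dien-16,14-olide F2. Corey–Bakshi–Shibata reduction ((R)-2-methyl-CBS-oxazaborolidine, catecholborane, toluene, −78 °C, the α-branched alkenyl group acting as the large substituent) then returns 25 with 7S.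

**Step 9 (indium Barbier).** The worries are the 13,14-syn facial selectivity and the handling of the free α-hydroxy aldehyde. The fallback enforces chelation with a Lewis acid on an α-alkoxy aldehyde and uses a preformed allylstannane (Keck-type SE2' addition) in place of the aqueous Barbier; it sets out from 6 and 18 and comes back at 20.
- 6 is treated with 4-methoxybenzyl trichloroacetimidate and catalytic camphorsulfonic acid to give tert-butyl{[(2R,3S)-2-[(4-methoxyphenyl)methoxy]-3-methyl-8-(trimethylsilyl)oct-7-yn-1-yl]oxy}diphenylsilane F3.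
- TBAF gives (2R,3S)-2-[(4-methoxyphenyl)methoxy]-3-methyloct-7-yn-1-ol F4, and Dess–Martin oxidation gives (2R,3S)-2-[(4-methoxyphenyl)methoxy]-3-methyloct-7-ynal F5.
- 18 is stannylated with (Bu3Sn)2 and catalytic Pd(PPh3)4 in THF to methyl (2Z,5E)-9-{[tert-butyl(dimethyl)silyl]oxy}-6-methyl-2-[(tributylstannyl)methyl]nona-2,5-dienoate F6.
- MgBr2·OEt2 (CH2Cl2, −25 °C) chelates the aldehyde and ether oxygens of F5, and F6 adds to the chelate through an open transition state to give methyl (3S,4R,5R,6S)-3-[(2E)-6-{[tert-butyl(dimethyl)silyl]oxy}-3-methylhex-2-en-1-yl]-4-hydroxy-5-[(4-methoxyphenyl)methoxy]-6-methyl-2-methylideneundec-10-ynoate F7 (13,14-syn and 1,14-syn).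
- Aqueous CF3CO2H in CH2Cl2 lactonises F7 and removes both the 4-methoxybenzyl and the silyl group to give 20.

**Step 4 (diol to α-hydroxy aldehyde).** The worry is glycol cleavage or over-oxidation. The fallback differentiates the two hydroxyls by protecting groups instead of by catalyst chemoselectivity; it sets out from 7 and comes back at 8. Et3SiOTf and 2,6-lutidine give (2R,3S)-3-methyl-1,2-bis[(triethylsilyl)oxy]oct-7-yne F8. Swern oxidation with warming to −40 °C cleaves and oxidises only the primary silyl ether to (2R,3S)-3-methyl-2-[(triethylsilyl)oxy]oct-7-ynal F9. AcOH–THF–H2O at 23 °C removes the secondary silyl group, and the resulting solution of 8 is used directly in step 9.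

## Further compounds

F1 | step 13 | (1S,3R,4R,7R,12S,13R,14R)-3,4-epoxy-7,13-dihydroxycembra-8(19),15(17)-dien-16,14-olide | C=C1CCC[C@H](C)[C@@H](O)[C@@H]2OC(=O)C(=C)[C@@H]2C[C@H]2O[C@]2(C)CC[C@H]1O
F2 | step 13 | (1S,3R,4R,12S,13R,14R)-3,4-epoxy-13-hydroxy-7-oxocembra-8(19),15(17)-dien-16,14-olide | C=C1CCC[C@H](C)[C@@H](O)[C@@H]2OC(=O)C(=C)[C@@H]2C[C@H]2O[C@]2(C)CCC1=O
F3 | step 9 | tert-butyl{[(2R,3S)-2-[(4-methoxyphenyl)methoxy]-3-methyl-8-(trimethylsilyl)oct-7-yn-1-yl]oxy}diphenylsilane | C[Si](C)(C)C#CCCC[C@H](C)[C@@H](OCc1ccc(OC)cc1)CO[Si](c1ccccc1)(c1ccccc1)C(C)(C)C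
F4 | step 9 | (2R,3S)-2-[(4-methoxyphenyl)methoxy]-3-methyloct-7-yn-1-ol | C#CCCC[C@H](C)[C@@H](OCc1ccc(OC)cc1)CO
F5 | step 9 | (2R,3S)-2-[(4-methoxyphenyl)methoxy]-3-methyloct-7-ynal | C#CCCC[C@H](C)[C@@H](OCc1ccc(OC)cc1)C=O
F6 | step 9 | methyl (2Z,5E)-9-{[tert-butyl(dimethyl)silyl]oxy}-6-methyl-2-[(tributylstannyl)methyl]nona-2,5-dienoate | CCCC[Sn](CCCC)(CCCC)C/C(C(=O)OC)=C\C/C=C(C)/CCCO[Si](C)(C)C(C)(C)C
F7 | step 9 | methyl (3S,4R,5R,6S)-3-[(2E)-6-{[tert-butyl(dimethyl)silyl]oxy}-3-methylhex-2-en-1-yl]-4-hydroxy-5-[(4-methoxyphenyl)methoxy]-6-methyl-2-methylideneundec-10-ynoate | C#CCCC[C@H](C)[C@@H](OCc1ccc(OC)cc1)[C@H](O)[C@@H](C/C=C(C)/CCCO[Si](C)(C)C(C)(C)C)C(=C)C(=O)OC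
F8 | step 4 | (2R,3S)-3-methyl-1,2-bis[(triethylsilyl)oxy]oct-7-yne | C#CCCC[C@H](C)[C@@H](O[Si](CC)(CC)CC)CO[Si](CC)(CC)CC
F9 | step 4 | (2R,3S)-3-methyl-2-[(triethylsilyl)oxy]oct-7-ynal | C#CCCC[C@H](C)[C@@H](O[Si](CC)(CC)CC)C=O
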